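Atom labels used throughout: O1, C2 (CHPh), C3, C4 (ketone), C4a, C5 (carbinol), C6 (ether carbon), C7 (ketone), C8, C8a as in a flavanone; C1′ (OCH2), C2′ (CH) and C3′ (CMe2) for the bridge. The target is compound 22.

## The problem

Compound 22 is a bicyclo[2.2.2]octenone with bridgeheads C5 and C8 and bridges C6–C7, C4a=C8a and C2′–C3′, to which a tetrahydrofuran (C5, C6, O, C1′, C2′) and a 2-phenyl-2,3-dihydropyran-4-one (O1, C2, C3, C4, C4a, C8a) are fused. C8 and C3′ form a vicinal pair of quaternary carbons, the hardest carbon–carbon bond of the skeleton to make. Of the five stereocentres, C5, C6 and C2′ are tied to C8 by the cage, so once C8 is fixed the ring closures allow only one arrangement; C2 is remote and must be set independently, which reduces the absolute problem to C8 and C2. The tertiary C5 hydroxyl is β to the C7 ketone and can be lost by retro-aldol cleavage. The C2–O1 bond opens by β-elimination from a C3 enolate, which would scramble C2, so strong base should not meet the finished pyranone. C1′ ends at the alcohol oxidation level, although C2′ must be nucleophilic when it is bonded to C5. The enabling feature is the C7 ketone flanked by the methyl-bearing carbons C6 and C8, which are joined on the other side by C5–C4a–C8a with oxygen on both ends: the pattern left by a double acylation of a ketone with a malonyl unit. The remaining ring atoms C6, C7, C8, C3′, C2′ and C1′ are those of a C-methylated dimedone if C1′ is bonded to C6 in place of oxygen.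

## Retrosynthesis

**C1′ oxidation level and O1–C8a (22 ⇒ 21 ⇒ 19).** The ether CH2 of 22 is taken back to lactol 21, and the O1–C8a bond of 21 is cut to give the δ-silyloxy β-diketone 19. Closing the pyranone this late keeps the C2–O1 bond away from all enolate chemistry. Because C5 is already sp3 in 19, C8a is the only carbonyl that can accept O1, so no regiochemical question arises. A cut at C2–O1 (oxa-Michael addition to a cinnamoyl group) would leave C2 uncontrolled. The forward steps need an acid-mediated desilylation and dehydration with retention at C2, then an ionic reduction of the lactol.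

**C2′–C5 (19 ⇒ 18 ⇒ 16).** The C5 carbinol is β to C1′, so with C1′ as a lactone carbonyl (18) the C2′–C5 bond is an aldol bond. Cutting it removes the cage and two stereocentres and leaves the bridged lactone 16. Because the acyl side chain is carried as an acidic β-triketone, the lactone reduction 18 → 19 can be run on its enolate. The forward reaction asks a lactone enolate to add to C5 although C5 belongs to that triketone; the tethers leave C5 as the only carbonyl within reach.

**C6–O (16 ⇒ 15).** The lactone oxygen is cut from C6 to give acid 15. An intermolecular hydroxylation of C6 would come from the face opposite the bulky chain on C8, which is the wrong face. The carboxyl hangs from that chain and can deliver oxygen only on the correct face. Acid 15 is monocyclic, with C8 as its only ring stereocentre. The forward step is an oxidative lactonisation that must pick C6 and close a seven-membered ring.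

**C4a–C4 (15 ⇒ 14 ⇒ 9 + 12).** The side chain is cut off as the enantiopure silyloxy acid 12, made in two steps from hydroxy ester 10 through 11. Placing this bond before the oxidation serves three ends: the acyl group blocks C4a, the most reactive carbon of trione 9; it brings C2 in the right configuration; and it turns the racemic ring into two diastereomers that can be separated. The forward reaction must put the acyl group on carbon, not oxygen.

**C1′–C6 reconnection (9 ⇒ 8).** Joining the ester carbon C1′ of 9 to C6 gives the bicyclo[3.3.1]nonane tetraone 8, in which both methyl-bearing quaternary carbons are bridgeheads. In the forward direction an alkoxide must cleave this one 1,3-dicarbonyl bond and no other (retro-Claisen).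

**C8–C8a and C5–C6 (8 ⇒ 5 + 6).** Both bonds to the C5–C4a–C8a unit are cut at once. This gives malonyl dichloride (6) and the achiral 1-methoxy-3-silyloxy diene 5, whose ring already holds the C8–C3′ bond. Cuts through C8–C3′ or C2′–C3′ would instead require a quaternary carbon to be made next to another one. The forward reaction must acylate C8 and C6 on carbon; the bicycle then fixes their relative configuration.

**Diene (5 ⇒ 4 ⇒ 3 ⇒ 2 ⇒ 1).** Removal of the silyl group, the C8 methyl, the enol ether methyl and the C6 methyl leads back to dimedone (1). Each forward step is an enolate or enol ether reaction of a cyclic 1,3-dione.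

## Roads not taken

**Alternative 1:** The cut is C5–C6 together with a temporary bond C4a–C7 that the target does not contain. Ketene A1, tethered through the C1′ oxygen to a bis(silyloxy)cyclohexadiene, would add across its C5=C4a enol ether to give cyclobutanone A2 with the tetrahydrofuran already closed. A 1,3-acyl shift of this 2-vinylcyclobutanone would then move C7 from C4a to C8 and open the four-membered ring into the bicyclo[2.2.2]octenone.
- Merits: C1′ is at its final oxidation level from the start, so no lactone reduction is needed. C5 and C6 follow from the single stereocentre C2′, which could be made enantioselectively, so no material is lost to a resolution.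
- Weak points: the acyl shift must form the C7–C8 bond at a fully substituted carbon next to CMe2. It competes with cycloreversion and decarbonylation of the cyclobutanone. An alkoxy ketene of this kind dimerises readily. C4a still has to be acylated afterwards.
- Comparison: this road is better in stereocontrol and in redox economy. The chosen plan sets against it a key step with close precedent, a C8–C3′ bond bought ready-made in dimedone, and cheap achiral fragments. It pays with the discarded diastereomer and a lactone reduction.

**Alternative 2:** The cut is C8–C8a and C5–C4a, a Diels–Alder disconnection of the bicyclo[2.2.2] core. Diene A3 and bromoynone A4 would give adduct A5. Both silyloxy groups of A3 polarise the diene so that C8 bonds to the bromine-bearing carbon. The bromide would later be displaced by the C2 oxygen, the C6=C7 silyl enol ether oxidised at C6, and the ether closed with C1′.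
- Merits: it is the most convergent plan. One step makes the carbocyclic cage and attaches the whole flavanone chain. The bromide fixes where O1 enters, and the C2′ stereocentre can direct the facial selectivity, so no resolution is needed.
- Weak points: both diene termini are fully substituted and C8 sits next to CMe2, so two quaternary carbons must form in a bimolecular cycloaddition with a disubstituted alkyne. Afterwards C6 must be oxygenated on the face of the C2′–C3′ bridge, the more hindered one, without a tether to enforce it.
- Comparison: if the cycloaddition worked, this road would be shorter than the chosen one and absolute from the start. The chosen plan forms its hindered bonds by acylation instead, which is far less sensitive to steric load, and sets C6–O by intramolecular delivery.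

**Alternative 3:** The cut is C2′–C3′. In acyl furanone A6 the C2′ enolate of the ring ketone would add to the β,β-dimethyl enone carbon C3′ and give the 6-oxabicyclo[3.2.1]octane dione A7.
- Merits: the entry is very short. The tetrahydrofuran, C6, C2′ and the correct oxidation level at C1′ are in place after one ring closure, and the single stereocentre of A6 controls the rest.
- Weak points: the Michael addition builds a quaternary carbon in a reversible endo closure. A7 still lacks the C8 methyl, C8a, C4a and the pyranone. C8 would have to be made quaternary late, between CMe2 and a ketone, and a second carbocycle closed onto C5. A7 is also a non-enolisable 1,3-diketone and open to retro-Claisen cleavage.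
- Comparison: its key step is simpler than the one chosen, but it covers less of the skeleton and postpones the hardest carbon to the end. The chosen key step delivers all six carbons of the carbocycle and both methyl-bearing quaternary centres at once.

Key step: step 5

Assumptions:
- The annulation gives 8 as the racemate. The single enantiomer is secured after the enantiopure acid 12 has been attached, by chromatographic separation of lactone 16 from its ring diastereomer at step 11. The SMILES of 8 shows the enantiomer that leads to 22.
- CIP descriptors at C5 and C2′ change along the route with the substituent priorities; the spatial arrangement does not.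

## Route

Step 1
Reactants: 1 dimedone (5,5-dimethylcyclohexane-1,3-dione)
Product: 2 2,5,5-trimethylcyclohexane-1,3-dione
Conditions: MeI, K2CO3, acetone, reflux
Reagents that add atoms: iodomethane, CI
Why: C-alkylation of the enolate of a cyclic 1,3-dione at the carbon between the carbonyls; this carbon becomes C6.

Step 2
Reactants: 2 2,5,5-trimethylcyclohexane-1,3-dione
Product: 3 3-methoxy-2,5,5-trimethylcyclohex-2-en-1-one
Conditions: HC(OMe)3, MeOH, TsOH (cat.), rt to 50 °C
Reagents that add atoms: trimethyl orthoformate, COC(OC)OC
Why: Acid-catalysed enol etherification of a symmetric 1,3-dione, so only one enol ether can form; its oxygen-bearing carbon is C1′.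

Step 3
Reactants: 3 3-methoxy-2,5,5-trimethylcyclohex-2-en-1-one
Product: 4 3-methoxy-2,5,5,6-tetramethylcyclohex-2-en-1-one (racemate)
Conditions: LiN(iPr)2, THF, −78 °C; MeI, −78 to 0 °C
Reagents that add atoms: iodomethane, CI
Why: Kinetic α′-deprotonation of a vinylogous ester and alkylation (Stork–Danheiser alkylation) puts the methyl group on C8; the new stereocentre is racemic and is erased in step 4.

Step 4
Reactants: 4 3-methoxy-2,5,5,6-tetramethylcyclohex-2-en-1-one
Product: 5 1-methoxy-2,4,5,5-tetramethyl-3-(trimethylsilyloxy)cyclohexa-1,3-diene
Conditions: LiN(iPr)2, THF, −78 °C; Me3SiCl, −78 to 0 °C; non-aqueous work-up, used crude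
Reagents that add atoms: chlorotrimethylsilane, C[Si](C)(C)Cl
Why: A second kinetic α′-deprotonation and O-silylation give the cross-conjugated silyl dienol ether; γ-deprotonation is the thermodynamic pathway and is avoided at −78 °C with the amide base.

Step 5
Reactants: 5 1-methoxy-2,4,5,5-tetramethyl-3-(trimethylsilyloxy)cyclohexa-1,3-diene; 6 malonyl dichloride
Product: 8 rac-(1R,5S)-1,5,8,8-tetramethylbicyclo[3.3.1]nonane-2,4,6,9-tetraone (enolised C5/C4a/C8a diketone), via keto acid chloride 7 (not isolated)
Conditions: 6 (1.3 equiv), CH2Cl2, −78 to 0 °C; pH 7 buffer work-up, then acidify to pH 3 (no hydroxide)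
Reagents that add atoms: none
Why: This is an Effenberger annulation, the double C-acylation of a ketone enol ether by malonyl dichloride, which is known to turn methyl and silyl enol ethers of cyclohexanones into bicyclo[3.3.1]nonane-2,4,9-triones. C8, the terminus of the silyl enol ether and the vinylogous terminus of the methoxy diene, attacks one acid chloride with loss of Me3SiCl and gives 7. The enol ether carbon C6 of 7 then attacks the second acid chloride (or the ketene derived from it), and the C1′ oxocarbenium ion loses its methyl group to chloride, which leaves the C1′ ketone. The carbocycle C5–C4a–C8a–C8–C7–C6 closes in this second acylation as a 6-(enolexo)-exo-trig process. The new stereocentres C6 and C8 are controlled only by the bicycle: a three-carbon bridge can span them only cis, and with no chiral element present 8 is racemic. The step needs C- over O-acylation and reaction at C8 before C6; the diene secures this because C8 is doubly activated, after which C6 is the only nucleophilic carbon that the tethered acid chloride reaches through a six-membered transition state. The work-up avoids hydroxide because the C1′–C6 bond of 8 is labile to retro-Claisen cleavage.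

Step 6
Reactants: 8 rac-(1R,5S)-1,5,8,8-tetramethylbicyclo[3.3.1]nonane-2,4,6,9-tetraone
Product: 9 methyl 3-(1,3-dimethyl-2,4,6-trioxocyclohexyl)-3-methylbutanoate (racemate at C8, enol tautomers)
Conditions: NaOMe (2.5 equiv), MeOH, 0 °C to rt; aq. HCl to pH 3
Reagents that add atoms: sodium methoxide, [Na+].[O-]C
Why: Retro-Claisen methanolysis: the C5/C4a/C8a diketone is stored as its enolate and C7 is shielded by two quaternary carbons, so methoxide adds to C1′ and expels the C6 enolate stabilised by C7 and C5. C6 loses its configuration, C8 keeps it, and the C1′ carboxyl is set free as the methyl ester.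

Step 7
Reactants: 10 ethyl (3R)-3-hydroxy-3-phenylpropanoate
Product: 11 ethyl (3R)-3-[(tert-butyldimethylsilyl)oxy]-3-phenylpropanoate
Conditions: tBuMe2SiCl, imidazole, DMF, rt
Reagents that add atoms: tert-butyldimethylsilyl chloride, CC(C)(C)[Si](C)(C)Cl
Why: Standard silylation of a secondary alcohol; the stereocentre, the future C2, is not touched.

Step 8
Reactants: 11 ethyl (3R)-3-[(tert-butyldimethylsilyl)oxy]-3-phenylpropanoate
Product: 12 (3R)-3-[(tert-butyldimethylsilyl)oxy]-3-phenylpropanoic acid
Conditions: LiOH, THF/MeOH/H2O, 0 °C to rt; cold aq. HCl to pH 3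
Reagents that add atoms: lithium hydroxide, [Li+].[OH-]
Why: Saponification of an ethyl ester; at or below room temperature the β-silyloxy group is not eliminated.

Step 9
Reactants: 9 methyl 3-(1,3-dimethyl-2,4,6-trioxocyclohexyl)-3-methylbutanoate; 12 (3R)-3-[(tert-butyldimethylsilyl)oxy]-3-phenylpropanoic acid
Product: 14 methyl 3-{5-[(3R)-3-[(tert-butyldimethylsilyl)oxy]-3-phenylpropanoyl]-1,3-dimethyl-2,4,6-trioxocyclohexyl}-3-methylbutanoate (both configurations at C8, enol tautomers), via enol ester 13 (not isolated)
Conditions: DCC, DMAP (1.2 equiv), CH2Cl2, 0 °C to rt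
Reagents that add atoms: none
Why: Carbodiimide O-acylation followed by DMAP-mediated O-to-C acyl migration is the standard way to 2-acylcyclohexane-1,3-diones; the acyl group settles on C4a, the only carbon where it gives an enolisable, chelated triketone. Racemic 9 and (R)-12 necessarily give the two C8 diastereomers in equal amounts.

Step 10
Reactants: 14 methyl 3-{5-[(3R)-3-[(tert-butyldimethylsilyl)oxy]-3-phenylpropanoyl]-1,3-dimethyl-2,4,6-trioxocyclohexyl}-3-methylbutanoate
Product: 15 3-{5-[(3R)-3-[(tert-butyldimethylsilyl)oxy]-3-phenylpropanoyl]-1,3-dimethyl-2,4,6-trioxocyclohexyl}-3-methylbutanoic acid (both configurations at C8)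
Conditions: LiOH, THF/MeOH/H2O, rt to 40 °C; cold aq. HCl to pH 3
Reagents that add atoms: lithium hydroxide, [Li+].[OH-]
Why: Saponification; the triketone and the C5/C6/C7 diketone are present as enolates and resist hydroxide. C3 is not acidic in the triketonate, so the β-silyloxy group is not eliminated.

Step 11
Reactants: 15 3-{5-[(3R)-3-[(tert-butyldimethylsilyl)oxy]-3-phenylpropanoyl]-1,3-dimethyl-2,4,6-trioxocyclohexyl}-3-methylbutanoic acid
Product: 16 (1S,6R)-8-[(3R)-3-[(tert-butyldimethylsilyl)oxy]-3-phenylpropanoyl]-1,5,5,6-tetramethyl-2-oxabicyclo[4.3.1]decane-3,7,9,10-tetraone, the (6S,8R) seven-membered lactone, isolated as the single diastereomer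
Conditions: PhI(OAc)2 (1.1 equiv), CH2Cl2/CF3CH2OH, 0 °C; chromatography to remove the (6R,8S) lactone formed from the other half of 15
Reagents that add atoms: none
Why: Oxidative lactonisation of a 1,3-dicarbonyl by hypervalent iodine (intramolecular α-acyloxylation): C6, the methyl-bearing enol carbon between C5 and C7, is the nucleophilic site of such 2-acyl triones while C4a is blocked, and the carboxylate displaces iodobenzene from C6. The carboxyl hangs from C8, so oxygen reaches C6 only on the face of the C3′ chain, which sets C6 cis to C8 (6S for 8R, 6R for 8S). The lactones are the first rigid compounds of the sequence, so the two diastereomers differ in shape and are separated here; the (6R,8S) lactone is discarded.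

Step 12
Reactants: 16 the (6S,8R) seven-membered lactone
Product: 18 cage lactone (2′S,5S,6S,8R) having C1′ as lactone carbonyl plus C5–O–SiEt3 plus the open (3R)-3-[(tert-butyldimethylsilyl)oxy]-3-phenylpropanoyl chain on C4a–H next to the C8a ketone, via bis-silyl enol ether 17 (not isolated)
Conditions: LiN(SiMe3)2 (2.2 equiv), THF, −78 °C; Et3SiOSO2CF3 (2.5 equiv), −78 to −20 °C; aq. NaHCO3, silica gel
Reagents that add atoms: triethylsilyl trifluoromethanesulfonate, CC[Si](CC)(CC)OS(=O)(=O)C(F)(F)F
Why: Proposed new method: a transannular Mukaiyama-type aldol onto a ring carbonyl of a β-triketone; the first equivalent of base stores the triketone as its enolate (so that C3 is not deprotonated), the second forms the C2′ lactone enolate, and Et3SiOSO2CF3 then O-silylates both, which turns the inert triketonate into an electrophilic silyloxy enedione and the enolate into a ketene silyl acetal held over C5 by the C8–C3′ and C6–O–C1′ tethers (C7 and C8a would require four-membered rings). The closest known reaction type is the silyl-triflate-promoted intramolecular Mukaiyama aldol addition of a ketene silyl acetal to a ketone or β-alkoxy enone; every O-silyl regioisomer of the triketone converges on the same C5 silyl ether, by aldol addition and silyl transfer or by Mukaiyama–Michael addition at a C5–O-silylated carbon (elimination is forbidden at the new bridgehead), and the enol silyl ether of 17 is hydrolysed on work-up. The two tethers allow a single mode of closure, which fixes C5 and C2′ in the arrangement of 22.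

Step 13
Reactants: 18 cage lactone (2′S,5S,6S,8R)
Product: 19 cage lactol (2′S,5R,6S,8R; both configurations at C1′): 18 with C1′ as CH(OH)
Conditions: NaH (1.1 equiv), THF, 0 °C; iBu2AlH (1.3 equiv), −78 °C; aq. potassium sodium tartrate
Reagents that add atoms: none
Why: The β-diketone is first stored as its enolate, which hydride does not reduce (in situ enolate protection); iBu2AlH then takes the γ-lactone to the lactol at −78 °C. The C7 ketone lies between two quaternary carbons and should react more slowly.

Step 14
Reactants: 19 cage lactol (2′S,5R,6S,8R)
Product: 21 lactol flavanone (2R,5R,6S,8R,2′S): compound 22 having C1′ as CH(OH), via desilylated hydroxy diketone 20 (not isolated)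
Conditions: aq. HF (48%), MeCN, 0 °C to rt
Reagents that add atoms: none
Why: HF removes both silyl groups; the freed C2 hydroxyl adds to the C8a ketone and the hemiketal dehydrates (cyclodehydration of a δ-hydroxy β-diketone to a 2,3-dihydro-4H-pyran-4-one). The C2–O bond is never broken, so C2 is retained, and with C5 already sp3 only C8a can accept O1.

Step 15
Reactants: 21 lactol flavanone (2R,5R,6S,8R,2′S)
Product: 22 target cage flavanone (2R,5R,6S,8R,2′R)
Conditions: Et3SiH, BF3·OEt2, CH2Cl2, −78 to −30 °C
Reagents that add atoms: none
Why: Ionic hydrogenation of a lactol: the Lewis acid forms the five-membered oxocarbenium ion and the silane delivers hydride, giving the cyclic ether. The vinylogous ester and the hindered C7 ketone are not reduced at this temperature, and C1′ becomes CH2, so no stereocentre is at stake.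

## Compound list

1 | dimedone (5,5-dimethylcyclohexane-1,3-dione) | CC1(C)CC(=O)CC(=O)C1 | starting material
2 | 2,5,5-trimethylcyclohexane-1,3-dione | CC1C(=O)CC(C)(C)CC1=O | intermediate
3 | 3-methoxy-2,5,5-trimethylcyclohex-2-en-1-one | COC1=C(C)C(=O)CC(C)(C)C1 | intermediate
4 | 3-methoxy-2,5,5,6-tetramethylcyclohex-2-en-1-one, racemate | COC1=C(C)C(=O)C(C)C(C)(C)C1 | intermediate
5 | 1-methoxy-2,4,5,5-tetramethyl-3-(trimethylsilyloxy)cyclohexa-1,3-diene | COC1=C(C)C(O[Si](C)(C)C)=C(C)C(C)(C)C1 | intermediate
6 | malonyl dichloride | O=C(Cl)CC(Cl)=O | starting material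
7 | 3-(4-methoxy-1,3,6,6-tetramethyl-2-oxocyclohex-3-en-1-yl)-3-oxopropanoyl chloride, racemate, not isolated | COC1=C(C)C(=O)C(C)(C(=O)CC(Cl)=O)C(C)(C)C1 | intermediate
8 | rac-(1R,5S)-1,5,8,8-tetramethylbicyclo[3.3.1]nonane-2,4,6,9-tetraone (enantiomer shown leads to 22) | C[C@@]12C(=O)CC(C)(C)[C@@](C)(C1=O)C(=O)CC2=O | intermediate
9 | methyl 3-(1,3-dimethyl-2,4,6-trioxocyclohexyl)-3-methylbutanoate, racemate | COC(=O)CC(C)(C)C1(C)C(=O)CC(=O)C(C)C1=O | intermediate
10 | ethyl (3R)-3-hydroxy-3-phenylpropanoate | CCOC(=O)C[C@H](c1ccccc1)O | starting material
11 | ethyl (3R)-3-[(tert-butyldimethylsilyl)oxy]-3-phenylpropanoate | CCOC(=O)C[C@H](c1ccccc1)O[Si](C)(C)C(C)(C)C | intermediate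
12 | (3R)-3-[(tert-butyldimethylsilyl)oxy]-3-phenylpropanoic acid | OC(=O)C[C@H](c1ccccc1)O[Si](C)(C)C(C)(C)C | intermediate
13 | methyl 3-(4-{[(3R)-3-[(tert-butyldimethylsilyl)oxy]-3-phenylpropanoyl]oxy}-1,5-dimethyl-2,6-dioxocyclohex-3-en-1-yl)-3-methylbutanoate, enol ester drawn at the C5 oxygen, not isolated | COC(=O)CC(C)(C)C1(C)C(=O)C=C(OC(=O)C[C@H](c2ccccc2)O[Si](C)(C)C(C)(C)C)C(C)C1=O | intermediate
14 | methyl 3-{5-[(3R)-3-[(tert-butyldimethylsilyl)oxy]-3-phenylpropanoyl]-1,3-dimethyl-2,4,6-trioxocyclohexyl}-3-methylbutanoate, both configurations at C8 | COC(=O)CC(C)(C)C1(C)C(=O)C(C(=O)C[C@H](c2ccccc2)O[Si](C)(C)C(C)(C)C)C(=O)C(C)C1=O | intermediate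
15 | 3-{5-[(3R)-3-[(tert-butyldimethylsilyl)oxy]-3-phenylpropanoyl]-1,3-dimethyl-2,4,6-trioxocyclohexyl}-3-methylbutanoic acid, both configurations at C8 | OC(=O)CC(C)(C)C1(C)C(=O)C(C(=O)C[C@H](c2ccccc2)O[Si](C)(C)C(C)(C)C)C(=O)C(C)C1=O | intermediate
16 | (1S,6R)-8-[(3R)-3-[(tert-butyldimethylsilyl)oxy]-3-phenylpropanoyl]-1,5,5,6-tetramethyl-2-oxabicyclo[4.3.1]decane-3,7,9,10-tetraone; (6S,8R) lactone, single diastereomer | O=C1CC(C)(C)[C@]2(C)C(=O)C(C(=O)C[C@H](c3ccccc3)O[Si](C)(C)C(C)(C)C)C(=O)[C@](C)(O1)C2=O | intermediate
17 | bis-silyl enol ether: 18 with the C8a oxygen as triethylsilyl enol ether (C8a=C4a), not isolated | CC1(C)[C@@H]2C(=O)O[C@]3(C)C(=O)[C@@]1(C)C(O[Si](CC)(CC)CC)=C(C(=O)C[C@H](c4ccccc4)O[Si](C)(C)C(C)(C)C)[C@]23O[Si](CC)(CC)CC | intermediate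
18 | cage lactone (2′S,5S,6S,8R): C1′ lactone carbonyl, C5–O–SiEt3, C8a ketone, C4a–H bearing the (3R)-3-[(tert-butyldimethylsilyl)oxy]-3-phenylpropanoyl group | CC1(C)[C@@H]2C(=O)O[C@]3(C)C(=O)[C@@]1(C)C(=O)C(C(=O)C[C@H](c4ccccc4)O[Si](C)(C)C(C)(C)C)[C@]23O[Si](CC)(CC)CC | intermediate
19 | cage lactol (2′S,5R,6S,8R): 18 with C1′ as CH(OH), both anomers | CC1(C)[C@@H]2C(O)O[C@]3(C)C(=O)[C@@]1(C)C(=O)C(C(=O)C[C@H](c4ccccc4)O[Si](C)(C)C(C)(C)C)[C@]23O[Si](CC)(CC)CC | intermediate
20 | desilylated hydroxy diketone: 19 with free C5 and C2 hydroxyls, not isolated | CC1(C)[C@@H]2C(O)O[C@]3(C)C(=O)[C@@]1(C)C(=O)C(C(=O)C[C@H](c4ccccc4)O)[C@]23O | intermediate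
21 | lactol flavanone (2R,5R,6S,8R,2′S): 22 with C1′ as CH(OH) | CC1(C)[C@@H]2C(O)O[C@]3(C)C(=O)[C@@]1(C)C1=C(C(=O)C[C@H](c4ccccc4)O1)[C@]23O | intermediate
22 | target cage flavanone (2R,5R,6S,8R,2′R), CNP0322161.2 | CC1(C)[C@@H]2CO[C@]3(C)C(=O)[C@@]1(C)C1=C(C(=O)C[C@H](c4ccccc4)O1)[C@]23O | target

## Step count and least certain steps

Total step count: 15. Longest linear sequence: 13 steps (steps 1–6 and 9–15, from dimedone); the side chain takes 2 steps (7 and 8).

**Step 12 (proposed new method).**
- What may go wrong: the ketene silyl acetal may be C-silylated or simply exchange silyl groups with the triketone without forming the C2′–C5 bond. The acceptor carbon is part of a delocalised system and is hindered by the quaternary C6. A retro-aldol opening on work-up is also possible if the C5 oxygen loses its silyl group.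
- Fallback with known reactions: close the pyranone before the aldol, so that the acceptor is a neutral vinylogous ester ketone. It sets out from 16. Aqueous HF in MeCN removes the silyl group and cyclodehydrates the freed δ-hydroxy triketone to lactone pyranone F1, which is purified by chromatography. LiN(SiMe3)2 (2.2 equiv) in THF at −78 °C, with a cold acetic acid quench, effects a conventional lithium enolate aldol addition to the cage lactone flavanone F2; the first equivalent stores the C4 ketone as its C3 enolate. The same enolate protection followed by iBu2AlH at −78 °C reduces the lactone, and the sequence returns to the route at 21.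
- Cost of the fallback: closure of the pyranone can now also take place at the C5 carbonyl, so its regiochemistry is no longer unambiguous, and strong base meets the C2–O1 bond twice.

**Step 5 (key step).**
- What may go wrong: O-acylation of the enol ethers and self-condensation of malonyl dichloride through its ketene compete with the second C-acylation, which has to form a quaternary carbon at the weakly nucleophilic α-carbon of a vinylogous ester. Retro-Claisen cleavage of the product can occur during work-up.
- Fallback: separate the two acylations and make the second one an acylketene reaction. It sets out from 5. Acylation with tert-butyl 3-chloro-3-oxopropanoate and ZnCl2 in CH2Cl2 gives keto ester F3. Acetone, trifluoroacetic anhydride and trifluoroacetic acid convert it into dioxinone F4. Heating F4 in toluene at 110 °C releases the acylketene, which adds to the enol ether at C6 by C-acylation or by [4+2] addition. Aqueous acid then frees the C1′ ketone, and the sequence returns to the route at 8.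

**Step 11.**
- What may go wrong: acetate or solvent may capture the C6 iodonium intermediate before the seven-membered ring closes, and the separation of 16 from its ring diastereomer may be poor because C2 is far from C6 and C8.
- Fallback: make the C6–O bond in two stages. It sets out from 15. N-Bromosuccinimide in CH2Cl2 gives bromo acid F5 as a mixture at C6. AgOSO2CF3 with 2,6-lutidine in MeCN abstracts bromide while the carboxylate, which reaches only the face of the C3′ chain, closes the ring from either C6 epimer. After the same chromatographic separation the sequence returns to the route at 16.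
- If the two lactones do not separate on silica gel, preparative HPLC on a chiral stationary phase is used at the same stage; this creates no new compounds.

**Step 13.**
- What may go wrong: hydride may also add to the C7 ketone, since ketones are normally more reactive than lactones and only steric shielding protects C7.
- Fallback: reduce both on purpose and restore the ketone last. It sets out from 18. Excess iBu2AlH after NaH gives the C7 carbinol lactol F6. Aqueous HF in MeCN gives the C7 carbinol lactol flavanone F7. Et3SiH with BF3·OEt2 gives the C7 carbinol ether F8. Dess–Martin periodinane oxidises the secondary C7 alcohol, leaves the tertiary C5 alcohol alone, and returns to the route at 22.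

## Further compounds

F1 | step 12 | lactone pyranone: 16 with the pyranone closed (O1 on C8a) in place of the silyloxy acyl chain, C6 and C8 configured as in 16, 2R | O=C1CC(C)(C)[C@]2(C)C3=C(C(=O)C[C@H](c4ccccc4)O3)C(=O)[C@](C)(O1)C2=O
F2 | step 12 | cage lactone flavanone: 22 with C1′ as lactone carbonyl | CC1(C)[C@@H]2C(=O)O[C@]3(C)C(=O)[C@@]1(C)C1=C(C(=O)C[C@H](c4ccccc4)O1)[C@]23O
F3 | step 5 | tert-butyl 3-(4-methoxy-1,3,6,6-tetramethyl-2-oxocyclohex-3-en-1-yl)-3-oxopropanoate, racemate | COC1=C(C)C(=O)C(C)(C(=O)CC(=O)OC(C)(C)C)C(C)(C)C1
F4 | step 5 | 6-(4-methoxy-1,3,6,6-tetramethyl-2-oxocyclohex-3-en-1-yl)-2,2-dimethyl-4H-1,3-dioxin-4-one, racemate | COC1=C(C)C(=O)C(C)(C2=CC(=O)OC(C)(C)O2)C(C)(C)C1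
F5 | step 11 | 3-{3-bromo-5-[(3R)-3-[(tert-butyldimethylsilyl)oxy]-3-phenylpropanoyl]-1,3-dimethyl-2,4,6-trioxocyclohexyl}-3-methylbutanoic acid, mixture at C6 and C8 | OC(=O)CC(C)(C)C1(C)C(=O)C(C(=O)C[C@H](c2ccccc2)O[Si](C)(C)C(C)(C)C)C(=O)C(C)(Br)C1=O
F6 | step 13 | C7 carbinol lactol: 19 with C7 as CH(OH) | CC1(C)[C@@H]2C(O)O[C@]3(C)C(O)[C@@]1(C)C(=O)C(C(=O)C[C@H](c4ccccc4)O[Si](C)(C)C(C)(C)C)[C@]23O[Si](CC)(CC)CC
F7 | step 13 | C7 carbinol lactol flavanone: 21 with C7 as CH(OH) | CC1(C)[C@@H]2C(O)O[C@]3(C)C(O)[C@@]1(C)C1=C(C(=O)C[C@H](c4ccccc4)O1)[C@]23O
F8 | step 13 | C7 carbinol ether: 22 with C7 as CH(OH) | CC1(C)[C@@H]2CO[C@]3(C)C(O)[C@@]1(C)C1=C(C(=O)C[C@H](c4ccccc4)O1)[C@]23O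
A1 | alternative 1 | 2-{[(1R)-2,4-bis(tert-butyldimethylsilyloxy)-5,6,6-trimethylcyclohexa-2,4-dien-1-yl]methoxy}prop-1-en-1-one (tethered ketene) | CC(=C=O)OC[C@@H]1C(O[Si](C)(C)C(C)(C)C)=CC(O[Si](C)(C)C(C)(C)C)=C(C)C1(C)C
A2 | alternative 1 | tetrahydrofuran-fused 2-vinylcyclobutanone with the C4a–C7 bond | CC1(C)[C@@H]2CO[C@]3(C)C(=O)[C@H](C(O[Si](C)(C)C(C)(C)C)=C1C)[C@]23O[Si](C)(C)C(C)(C)C
A3 | alternative 2 | (6R)-1,3-bis(tert-butyldimethylsilyloxy)-6-[(tert-butyldimethylsilyloxy)methyl]-2,4,5,5-tetramethylcyclohexa-1,3-diene | CC1(C)[C@H](CO[Si](C)(C)C(C)(C)C)C(O[Si](C)(C)C(C)(C)C)=C(C)C(O[Si](C)(C)C(C)(C)C)=C1C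
A4 | alternative 2 | (5R)-1-bromo-5-[(tert-butyldimethylsilyl)oxy]-5-phenylpent-1-yn-3-one | BrC#CC(=O)C[C@H](c1ccccc1)O[Si](C)(C)C(C)(C)C
A5 | alternative 2 | bicyclo[2.2.2]octadiene adduct with C8a bromide and C7 silyl enol ether | CC1(C)[C@H](CO[Si](C)(C)C(C)(C)C)[C@]2(O[Si](C)(C)C(C)(C)C)C(C)=C(O[Si](C)(C)C(C)(C)C)[C@@]1(C)C(Br)=C2C(=O)C[C@H](c1ccccc1)O[Si](C)(C)C(C)(C)C
A6 | alternative 3 | (2S)-2-methyl-2-(3-methylbut-2-enoyl)oxolan-3-one | CC(C)=CC(=O)[C@@]1(C)OCCC1=O
A7 | alternative 3 | 2,2,5-trimethyl-6-oxabicyclo[3.2.1]octane-4,8-dione | CC1(C)[C@@H](C2=O)CO[C@]2(C)C(=O)C1
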